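**Plan**

- Retrosynthesis: the veratrate C8–O bond and the C3–C4 epoxide are cut last. The seven-membered ring is then cut at C6–C7 and C8–C9 in one operation, which releases a two-carbon alkynylboronate (C7–C8 with the isopropyl group) and a trans-4,5-disubstituted 1-methylcyclopentene that carries a propenyl group on C5 and a vinyl carbinol on C1.
- Enabling feature: C6 and C9 hang trans on C5 and C1 of ring A, so this 1,6-diene cannot close on itself (that would give a trans-fused bicyclo[3.3.0]octadiene) and can only be joined through the alkyne. The boron left on C8 then becomes the C8 oxygen, which lies 1,3 to the tertiary C10 hydroxyl.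
- Forward order: ring A first (conjugate addition and alkylation on a menthyloxybutenolide, then ring-closing metathesis), then the C10 carbinol, then the seven-membered ring by tandem enyne metathesis, then adjustment of C8/C7, esterification, and the epoxide last.
- Stereochemistry: C5 and C1 come from the (5R)-menthyloxy acetal (anti addition, anti alkylation). C10 comes from Felkin–Anh addition next to C1. C8 is first set anti to the C10 hydroxyl by internal hydride delivery, C7 is set by hydrogenation directed by that C8 hydroxyl, and C8 is then corrected by a syn-1,3 reduction. C3/C4 come from the D-fructose-derived Shi ketone.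

Key step: step 9

Numbering: the guaiane numbering of the target is used for all intermediates (ring A = C1–C5 with the methyl on C4; seven-membered ring = C1, C5–C10; isopropyl on C7, ester oxygen on C8, tertiary hydroxyl and methyl on C10).

Assumption: (5R)-5-(l-menthyloxy)furan-2(5H)-one is taken as purchasable; it is otherwise made from furfural and l-menthol.

**Route**

Step 1
Reactants: 1 (5R)-5-[(1R,2S,5R)-menthyloxy]furan-2(5H)-one
Product: 3 (4S,5R)-5-(menthyloxy)-4-(prop-1-en-2-yl)dihydrofuran-2(3H)-one, via silyl ketene acetal 2 (not isolated)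
Conditions: CH2=C(CH3)MgBr, CuBr·SMe2 (10 mol%), Me3SiCl, THF, −78 °C; aq. NH4Cl
Reagents that add atoms: isopropenylmagnesium bromide, CC(=C)[Mg]Br
Why: Copper-catalysed, chlorosilane-accelerated conjugate addition of the Grignard reagent should occur on the butenolide face opposite the menthyloxy group at the acetal carbon, which sets C5 of the target (4S in the lactone); the silyl ketene acetal is cleaved on work-up.

Step 2
Reactants: 3 (4S,5R)-5-(menthyloxy)-4-(prop-1-en-2-yl)dihydrofuran-2(3H)-one
Product: 5 (3R,4S,5R)-3-allyl-5-(menthyloxy)-4-(prop-1-en-2-yl)dihydrofuran-2(3H)-one, via lithium enolate 4 (not isolated)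
Conditions: LiN(SiMe3)2, THF, −78 °C; allyl bromide, −78 → −30 °C
Reagents that add atoms: allyl bromide, C=CCBr
Why: Lactone enolate alkylation should place the allyl group trans to the neighbouring isopropenyl group, which sets C1 (3R) and the trans C1/C5 relation of the later ring fusion.

Step 3
Reactants: 5 (3R,4S,5R)-3-allyl-5-(menthyloxy)-4-(prop-1-en-2-yl)dihydrofuran-2(3H)-one
Product: 7 (2R,3S)-2-allyl-3-formyl-N-methoxy-N,4-dimethylpent-4-enamide, via hemiacetal 6 (not isolated)
Conditions: MeNHOMe·HCl, AlMe3, CH2Cl2, 0 °C → rt; aq. KNaC4H4O6 (potassium sodium tartrate)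
Reagents that add atoms: N,O-dimethylhydroxylamine hydrochloride, CNOC.Cl
Why: Weinreb aminolysis of the lactone with the aluminium amide should open the acylal, and the released hemiacetal loses menthol to give the aldehyde, so C10 (amide) and C6 (aldehyde) are differentiated and the auxiliary is removed without touching a stereocentre.

Step 4
Reactants: 7 (2R,3S)-2-allyl-3-formyl-N-methoxy-N,4-dimethylpent-4-enamide
Product: 8 (1R,5S)-5-formyl-N-methoxy-N,4-dimethylcyclopent-3-ene-1-carboxamide
Conditions: second-generation Grubbs catalyst (3 mol%), CH2Cl2, 40 °C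
Reagents that add atoms: none
Why: Ring-closing metathesis of the allyl and isopropenyl groups should give the trisubstituted cyclopentene (ring A) with loss of ethene; aldehyde and Weinreb amide are tolerated and the trans C1/C5 centres are not affected.

Step 5
Reactants: 8 (1R,5S)-5-formyl-N-methoxy-N,4-dimethylcyclopent-3-ene-1-carboxamide
Product: 9 (1R,5S)-N-methoxy-N,4-dimethyl-5-[(Z)-prop-1-enyl]cyclopent-3-ene-1-carboxamide
Conditions: EtPPh3Br, KN(SiMe3)2, THF, −78 → 0 °C
Reagents that add atoms: ethyltriphenylphosphonium bromide, CC[P+](c1ccccc1)(c1ccccc1)c1ccccc1.[Br-]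
Why: Wittig olefination with the unstabilised ylide at low temperature should convert only the aldehyde, give the (Z)-propenyl group without epimerising C5, and supply the less reactive 1,2-disubstituted C6 alkene needed in step 9.

Step 6
Reactants: 9 (1R,5S)-N-methoxy-N,4-dimethyl-5-[(Z)-prop-1-enyl]cyclopent-3-ene-1-carboxamide
Product: 10 1-{(1R,5S)-4-methyl-5-[(Z)-prop-1-enyl]cyclopent-3-en-1-yl}prop-2-en-1-one
Conditions: CH2=CHMgBr, THF, −20 → 0 °C; cold aq. NH4Cl
Reagents that add atoms: vinylmagnesium bromide, C=C[Mg]Br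
Why: Weinreb ketone synthesis: the chelated tetrahedral intermediate prevents over-addition and should give the vinyl ketone on work-up.

Step 7
Reactants: 10 1-{(1R,5S)-4-methyl-5-[(Z)-prop-1-enyl]cyclopent-3-en-1-yl}prop-2-en-1-one
Product: 11 (2S)-2-{(1R,5S)-4-methyl-5-[(Z)-prop-1-enyl]cyclopent-3-en-1-yl}but-3-en-2-ol
Conditions: MeLi, Et2O, −78 °C; aq. NH4Cl
Reagents that add atoms: methyllithium, [Li]C
Why: 1,2-Addition of methyllithium to the enone under Felkin–Anh control (C1–C5 bond anti to the nucleophile, the C1 hydrogen on the side of approach) should favour the (S)-C10 carbinol; the minor epimer would be removed by chromatography.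

Step 8
Reactants: 12 3-methylbut-1-yne; 13 2-isopropoxy-4,4,5,5-tetramethyl-1,3,2-dioxaborolane
Product: 16 4,4,5,5-tetramethyl-2-(3-methylbut-1-ynyl)-1,3,2-dioxaborolane, via lithium acetylide 14 (not isolated), via lithium borate complex 15 (not isolated)
Conditions: n-BuLi, THF, −78 °C; 13, −78 °C; HCl in Et2O, −78 °C → rt
Reagents that add atoms: none
Why: Deprotonation of the terminal alkyne, borylation with the isopropyl pinacol borate and anhydrous acid cleavage of the borate complex is the standard synthesis of alkynyl pinacolboronates; no stereocentre is involved.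

Step 9
Reactants: 11 (2S)-2-{(1R,5S)-4-methyl-5-[(Z)-prop-1-enyl]cyclopent-3-en-1-yl}but-3-en-2-ol; 16 4,4,5,5-tetramethyl-2-(3-methylbut-1-ynyl)-1,3,2-dioxaborolane
Product: 17 (1R,5S)-8-(pinacolatoboryl)guaia-3,6,8-trien-10-ol (C10 arranged as in 11; formally 10R because boron raises the rank of C9)
Conditions: 16 (3 equiv), second-generation Hoveyda–Grubbs catalyst (10 mol%), toluene, 80 °C
Reagents that add atoms: none
Why: Proposed new method: the ruthenium alkylidene should form at the terminal C9 vinyl group (activated by the free allylic C10 hydroxyl), add across the alkynylboronate so that C9 bonds to the boron-bearing carbon C8 and the carbene moves to the isopropyl-bearing carbon C7, and this vinylcarbene then closes on the C6 propenyl group, expelling the ethylidene carbene that carries the chain (overall loss of propene). The closest known reaction types are the tandem intermolecular enyne cross-metathesis/ring-closing metathesis of terminal alkynes with dienes or cycloalkenes to cyclic 1,3-dienes and the enyne cross-metathesis of alkynylboronates to 2-boryl-1,3-dienes. The seven-membered ring is closed by ring-closing metathesis of the C7 carbene onto the C6 alkene, which needs the new C8=C9 bond to carry C7 and C10 cis; the other geometric isomer cannot close and is expected to be recycled by reversible metathesis. No stereocentre is formed, and C1, C5 and C10 are untouched. Chemoselectivity over direct diene closure is secured by ring A, because C6 and C9 hang trans on C5 and C1 and their direct union would need a trans-fused bicyclo[3.3.0]octadiene. Regioselectivity (isopropyl next to C6, boron next to C9) rests on initiation at the monosubstituted, hydroxyl-activated C9 alkene rather than the 1,2-disubstituted C6 alkene, and on the polarisation of the alkynylboronate, which should place the alkylidene carbon on the boron-bearing carbon.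

Step 10
Reactants: 17 (1R,5S)-8-(pinacolatoboryl)guaia-3,6,8-trien-10-ol
Product: 19 (1R,5S,10S)-10-hydroxyguaia-3,6-dien-8-one, via dienol 18 (not isolated)
Conditions: 30% H2O2, aq. NaHCO3, THF, 0 °C
Reagents that add atoms: hydrogen peroxide, OO
Why: Oxidation of the alkenyl C–B bond by hydroperoxide (1,2-migration with retention) should give the dienol, which ketonises at C9 into conjugation with the C6=C7 bond; the buffered medium spares the tertiary aldol and the enone.

Step 11
Reactants: 19 (1R,5S,10S)-10-hydroxyguaia-3,6-dien-8-one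
Product: 20 (1R,5S,8S,10S)-guaia-3,6-diene-8,10-diol
Conditions: Me4NBH(OAc)3, MeCN/AcOH, −30 °C
Reagents that add atoms: none
Why: Evans–Saksena reduction: the tertiary C10 hydroxyl exchanges an acetate on boron and should deliver hydride internally to the C8 carbonyl from its own face, giving the 1,3-anti diol (8S) without conjugate reduction.

Step 12
Reactants: 20 (1R,5S,8S,10S)-guaia-3,6-diene-8,10-diol
Product: 21 (1R,5S,7R,8S,10S)-guai-3-ene-8,10-diol
Conditions: H2 (60 bar), [Rh(nbd)(dppb)]BF4 (10 mol%), CH2Cl2, rt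
Reagents that add atoms: none
Why: Hydroxyl-directed hydrogenation with the cationic rhodium–diphosphine complex: the allylic C8 hydroxyl binds the metal and hydrogen should be delivered to C7 on the same face, placing the isopropyl group trans to the C8 oxygen (7R) and leaving the unfunctionalised ring A alkene untouched.

Step 13
Reactants: 21 (1R,5S,7R,8S,10S)-guai-3-ene-8,10-diol
Product: 22 (1R,5S,7R,10S)-10-hydroxyguai-3-en-8-one
Conditions: Dess–Martin periodinane, NaHCO3, CH2Cl2, 0 °C
Reagents that add atoms: none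
Why: Dess–Martin oxidation under buffered conditions should convert the secondary alcohol to the ketone without touching the tertiary alcohol or epimerising C7.

Step 14
Reactants: 22 (1R,5S,7R,10S)-10-hydroxyguai-3-en-8-one
Product: 24 (1R,5S,7R,8R,10S)-guai-3-ene-8,10-diol, via diethylboron chelate 23 (not isolated)
Conditions: Et2BOMe, THF/MeOH, −78 °C; NaBH4; AcOH, then MeOH co-evaporation
Reagents that add atoms: none
Why: Narasaka–Prasad reduction: boron chelates the C10 oxygen and the C8 carbonyl, and borohydride should attack from the face opposite the chelate and the C7 isopropyl group, giving the 1,3-syn diol with the C8 oxygen cis to isopropyl (8R).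

Step 15
Reactants: 24 (1R,5S,7R,8R,10S)-guai-3-ene-8,10-diol; 25 3,4-dimethoxybenzoyl chloride
Product: 26 (1R,5S,7R,8R,10S)-10-hydroxyguai-3-en-8-yl 3,4-dimethoxybenzoate
Conditions: 25, pyridine, DMAP (cat.), CH2Cl2, 0 °C → rt
Reagents that add atoms: none
Why: Acylation with the acid chloride under nucleophilic catalysis (DMAP) should esterify only the secondary C8 alcohol; the tertiary C10 alcohol does not react.

Step 16
Reactants: 26 (1R,5S,7R,8R,10S)-10-hydroxyguai-3-en-8-yl 3,4-dimethoxybenzoate
Product: 27 (1R,3R,4S,5S,7R,8R,10S)-3,4-epoxy-10-hydroxyguaian-8-yl 3,4-dimethoxybenzoate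
Conditions: D-fructose-derived Shi ketone (30 mol%), KHSO5 (as the triple salt 2KHSO5·KHSO4·K2SO4), K2CO3, Bu4NHSO4, MeCN/dimethoxymethane/aq. buffer, 0 °C
Reagents that add atoms: potassium peroxymonosulfate, [K+].[O-]S(=O)(=O)OO
Why: Shi epoxidation: the dioxirane of the D-fructose-derived ketone transfers oxygen to the only remaining alkene through the spiro transition state, and reagent control as for 1-substituted cycloalkenes should give the 3R,4S epoxide in a medium where the tertiary hydroxyl has no directing role.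

**Compound list**

1 | (5R)-5-[(1R,2S,5R)-menthyloxy]furan-2(5H)-one | O=C1O[C@@H](O[C@@H]2C[C@H](C)CC[C@H]2C(C)C)C=C1 | starting material
2 | (4S,5R)-5-(menthyloxy)-4-(prop-1-en-2-yl)-2-(trimethylsilyloxy)-4,5-dihydrofuran | C[Si](C)(C)OC1=C[C@@H](C(C)=C)[C@H](O[C@@H]2C[C@H](C)CC[C@H]2C(C)C)O1 | intermediate
3 | (4S,5R)-5-(menthyloxy)-4-(prop-1-en-2-yl)dihydrofuran-2(3H)-one | O=C1O[C@@H](O[C@@H]2C[C@H](C)CC[C@H]2C(C)C)[C@H](C(C)=C)C1 | intermediate
4 | lithium enolate of 3 | [Li+].[O-]C1=C[C@@H](C(C)=C)[C@H](O[C@@H]2C[C@H](C)CC[C@H]2C(C)C)O1 | intermediate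
5 | (3R,4S,5R)-3-allyl-5-(menthyloxy)-4-(prop-1-en-2-yl)dihydrofuran-2(3H)-one | O=C1O[C@@H](O[C@@H]2C[C@H](C)CC[C@H]2C(C)C)[C@H](C(C)=C)[C@H]1CC=C | intermediate
6 | (2R,3S)-2-allyl-3-[hydroxy(menthyloxy)methyl]-N-methoxy-N,4-dimethylpent-4-enamide | CON(C)C(=O)[C@@H]([C@H]([C@@H](O)O[C@@H]1C[C@H](C)CC[C@H]1C(C)C)C(C)=C)CC=C | intermediate
7 | (2R,3S)-2-allyl-3-formyl-N-methoxy-N,4-dimethylpent-4-enamide | CON(C)C(=O)[C@@H]([C@H](C=O)C(C)=C)CC=C | intermediate
8 | (1R,5S)-5-formyl-N-methoxy-N,4-dimethylcyclopent-3-ene-1-carboxamide | CON(C)C(=O)[C@@H]1CC=C(C)[C@H]1C=O | intermediate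
9 | (1R,5S)-N-methoxy-N,4-dimethyl-5-[(Z)-prop-1-enyl]cyclopent-3-ene-1-carboxamide | CON(C)C(=O)[C@@H]1CC=C(C)[C@H]1/C=C\C | intermediate
10 | 1-{(1R,5S)-4-methyl-5-[(Z)-prop-1-enyl]cyclopent-3-en-1-yl}prop-2-en-1-one | C=CC(=O)[C@@H]1CC=C(C)[C@H]1/C=C\C | intermediate
11 | (2S)-2-{(1R,5S)-4-methyl-5-[(Z)-prop-1-enyl]cyclopent-3-en-1-yl}but-3-en-2-ol | C=C[C@](C)(O)[C@@H]1CC=C(C)[C@H]1/C=C\C | intermediate
12 | 3-methylbut-1-yne | CC(C)C#C | starting material
13 | 2-isopropoxy-4,4,5,5-tetramethyl-1,3,2-dioxaborolane | CC(C)OB1OC(C)(C)C(C)(C)O1 | starting material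
14 | lithium 3-methylbut-1-ynide | [Li]C#CC(C)C | intermediate
15 | lithium isopropoxy(3-methylbut-1-ynyl)(pinacolato)borate | [Li+].CC(C)C#C[B-]1(OC(C)C)OC(C)(C)C(C)(C)O1 | intermediate
16 | 4,4,5,5-tetramethyl-2-(3-methylbut-1-ynyl)-1,3,2-dioxaborolane | CC(C)C#CB1OC(C)(C)C(C)(C)O1 | intermediate
17 | (1R,5S)-8-(pinacolatoboryl)guaia-3,6,8-trien-10-ol (C10 as in 11) | CC1(C)OB(OC1(C)C)C2=C[C@](C)(O)[C@@H]3CC=C(C)[C@H]3C=C2C(C)C | intermediate
18 | (1R,5S)-guaia-3,6,8-triene-8,10-diol (dienol; C10 as in 11) | OC1=C[C@](C)(O)[C@@H]2CC=C(C)[C@H]2C=C1C(C)C | intermediate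
19 | (1R,5S,10S)-10-hydroxyguaia-3,6-dien-8-one | O=C1C[C@](C)(O)[C@@H]2CC=C(C)[C@H]2C=C1C(C)C | intermediate
20 | (1R,5S,8S,10S)-guaia-3,6-diene-8,10-diol | O[C@H]1C[C@](C)(O)[C@@H]2CC=C(C)[C@H]2C=C1C(C)C | intermediate
21 | (1R,5S,7R,8S,10S)-guai-3-ene-8,10-diol | O[C@H]1C[C@](C)(O)[C@@H]2CC=C(C)[C@H]2C[C@@H]1C(C)C | intermediate
22 | (1R,5S,7R,10S)-10-hydroxyguai-3-en-8-one | O=C1C[C@](C)(O)[C@@H]2CC=C(C)[C@H]2C[C@@H]1C(C)C | intermediate
23 | 10-O-diethylboryl derivative of 22 (boron chelate) | O=C1C[C@](C)(OB(CC)CC)[C@@H]2CC=C(C)[C@H]2C[C@@H]1C(C)C | intermediate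
24 | (1R,5S,7R,8R,10S)-guai-3-ene-8,10-diol | O[C@@H]1C[C@](C)(O)[C@@H]2CC=C(C)[C@H]2C[C@@H]1C(C)C | intermediate
25 | 3,4-dimethoxybenzoyl chloride | COc1ccc(C(Cl)=O)cc1OC | starting material
26 | (1R,5S,7R,8R,10S)-10-hydroxyguai-3-en-8-yl 3,4-dimethoxybenzoate | COc1ccc(C(=O)O[C@@H]2C[C@](C)(O)[C@@H]3CC=C(C)[C@H]3C[C@@H]2C(C)C)cc1OC | intermediate
27 | (1R,3R,4S,5S,7R,8R,10S)-3,4-epoxy-10-hydroxyguaian-8-yl 3,4-dimethoxybenzoate | COc1ccc(C(=O)O[C@@H]2C[C@](C)(O)[C@@H]3C[C@H]4O[C@@]4(C)[C@H]3C[C@@H]2C(C)C)cc1OC | target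

**Count and risks**

Total step count: 16. Longest linear sequence: 15 steps (steps 1–7 and 9–16; step 8 is a side branch).

Most likely to fail, riskiest first:

1. Step 9 (Proposed new method). The hindered C9 carbene may insert the internal alkynylboronate slowly or with the opposite orientation, or the C8=C9 bond may form with the geometry that cannot close, so that oligomers or open-chain dienes result. The fallback uses known chemistry and runs from 11 back to 19. Diene 11 is treated with the terminal alkyne 12 and second-generation Grubbs catalyst; terminal alkynes are the established partners of this tandem enyne cross-metathesis/ring-closing metathesis and put the alkylidene carbon on the unsubstituted alkyne carbon, which should give (1R,5S,10S)-guaia-3,6,8-trien-10-ol F1. The C8 oxygen is then brought in from the tertiary alcohol: VO(acac)2 with t-BuOOH epoxidises only the allylic C8=C9 bond, syn to the hydroxyl, to give (1R,5S,10R)-8,9-epoxyguaia-3,6-dien-10-ol (epoxide cis to the hydroxyl) F2. NaAlH2(OCH2CH2OCH3)2 opens this 2,3-epoxy alcohol at C9 by internal hydride delivery to give (1R,5S,8R,10S)-guaia-3,6-diene-8,10-diol F3, and MnO2 oxidises its allylic C8 carbinol to enone 19.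

2. Step 12. The trisubstituted, isopropyl-bearing C6=C7 bond may bind the rhodium centre too slowly, or the ring A double bond may be reduced as well (loss of chemoselectivity). The fallback runs from 19 to 22: conjugate reduction of enone 19 with [(Ph3P)CuH]6, which does not touch isolated alkenes, gives ketone 22 after protonation of the enolate, so steps 11–13 fall away. C7 then rests on protonation instead of hydroxyl direction, and the C7 epimers would be equilibrated with DBU before step 14 if needed. This fallback makes no compound outside the list (F0).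

3. Step 7. Facial selectivity of methyl addition to the open-chain vinyl ketone may be poor, because the C1 centre only distinguishes two ring carbons. The fallback sets C10 by reagent control and runs from 9 to 11. MeMgBr converts Weinreb amide 9 into 1-{(1R,5S)-4-methyl-5-[(Z)-prop-1-enyl]cyclopent-3-en-1-yl}ethanone F4. Horner–Wadsworth–Emmons reaction with triethyl phosphonoacetate and NaH gives ethyl (E)-3-{(1R,5S)-4-methyl-5-[(Z)-prop-1-enyl]cyclopent-3-en-1-yl}but-2-enoate F5, and i-Bu2AlH reduces it to (E)-3-{(1R,5S)-4-methyl-5-[(Z)-prop-1-enyl]cyclopent-3-en-1-yl}but-2-en-1-ol F6. Sharpless epoxidation with Ti(OiPr)4, diethyl D-(−)-tartrate and t-BuOOH gives [(2R,3R)-3-methyl-3-{(1R,5S)-4-methyl-5-[(Z)-prop-1-enyl]cyclopent-3-en-1-yl}oxiran-2-yl]methanol F7, in which C10 already carries its oxygen in the required arrangement. I2, PPh3 and imidazole give (2S,3R)-2-(iodomethyl)-3-methyl-3-{(1R,5S)-4-methyl-5-[(Z)-prop-1-enyl]cyclopent-3-en-1-yl}oxirane F8, and Zn in ethanol opens the epoxide by reductive elimination to the tertiary allylic alcohol 11.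

Further compounds
F1 | step 9 | (1R,5S,10S)-guaia-3,6,8-trien-10-ol | C1=C[C@](C)(O)[C@@H]2CC=C(C)[C@H]2C=C1C(C)C
F2 | step 9 | (1R,5S,10R)-8,9-epoxyguaia-3,6-dien-10-ol (epoxide cis to the hydroxyl) | O1[C@@H]2[C@H]1[C@](C)(O)[C@@H]3CC=C(C)[C@H]3C=C2C(C)C
F3 | step 9 | (1R,5S,8R,10S)-guaia-3,6-diene-8,10-diol | O[C@@H]1C[C@](C)(O)[C@@H]2CC=C(C)[C@H]2C=C1C(C)C
F0 | step 12 | none | none
F4 | step 7 | 1-{(1R,5S)-4-methyl-5-[(Z)-prop-1-enyl]cyclopent-3-en-1-yl}ethanone | CC(=O)[C@@H]1CC=C(C)[C@H]1/C=C\C
F5 | step 7 | ethyl (E)-3-{(1R,5S)-4-methyl-5-[(Z)-prop-1-enyl]cyclopent-3-en-1-yl}but-2-enoate | CCOC(=O)/C=C(\C)[C@@H]1CC=C(C)[C@H]1/C=C\C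
F6 | step 7 | (E)-3-{(1R,5S)-4-methyl-5-[(Z)-prop-1-enyl]cyclopent-3-en-1-yl}but-2-en-1-ol | OC/C=C(\C)[C@@H]1CC=C(C)[C@H]1/C=C\C
F7 | step 7 | [(2R,3R)-3-methyl-3-{(1R,5S)-4-methyl-5-[(Z)-prop-1-enyl]cyclopent-3-en-1-yl}oxiran-2-yl]methanol | OC[C@H]1O[C@]1(C)[C@@H]2CC=C(C)[C@H]2/C=C\C
F8 | step 7 | (2S,3R)-2-(iodomethyl)-3-methyl-3-{(1R,5S)-4-methyl-5-[(Z)-prop-1-enyl]cyclopent-3-en-1-yl}oxirane | IC[C@H]1O[C@]1(C)[C@@H]2CC=C(C)[C@H]2/C=C\C
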